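**Assumption:** the target contains no stereocentre (it is achiral), so the SMILES defines one compound and no stereocontrol is needed.

**Retrosynthetic overview**
1. Target 12 ⇒ tridepside 9 by hydroxylation of the one unhindered C–H (C4 of terminal ring C); the free 4-OH of the orsellinoyl unit is carried as C–H until the last step, so no protecting group is used.
2. 9 ⇒ didepside 4 + 6-methylsalicylic acid 5 by an aryl C–O disconnection of the B–C depside bond (C4–H of ring B → C4–O–acyl; new one-pot C–H borylation / copper-mediated acyloxylation).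
3. 4 ⇒ methyl orsellinate 1 + 2-methoxy-6-methylbenzoic acid 2 by an acyl C–O disconnection (classical depside condensation at the free 4-OH).
4. No ring is formed: the three benzene rings are bought intact and joined in the order A (from 1), B (from 2), C (from 5).

**Route**

Step 1
Reactants: 1 methyl 2,4-dihydroxy-6-methylbenzoate (methyl orsellinate); 2 2-methoxy-6-methylbenzoic acid
Product: 4 methyl 2-hydroxy-4-[(2-methoxy-6-methylbenzoyl)oxy]-6-methylbenzoate, via mixed trifluoroacetic anhydride 3 (not isolated)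
Conditions: TFAA (4 equiv), toluene, 0 °C → rt, 4 h; aq. NaHCO3
Reagents that add atoms: trifluoroacetic anhydride, O=C(OC(=O)C(F)(F)F)C(F)(F)F (its CF3CO group is carried only by 3; nothing of it remains in 4)
Why: TFAA-mediated depside condensation (mixed-anhydride esterification): 3 ionises to the ortho-methoxy-stabilised aroyl cation, which acylates the free 4-OH of 1, while the 2-OH is held in the hydrogen bond to the ester and stays free; no stereocentre is formed.

Step 2
Reactants: 4 methyl 2-hydroxy-4-[(2-methoxy-6-methylbenzoyl)oxy]-6-methylbenzoate; 5 2-hydroxy-6-methylbenzoic acid (6-methylsalicylic acid)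
Product: 9 methyl 2-hydroxy-4-({4-[(2-hydroxy-6-methylbenzoyl)oxy]-2-methoxy-6-methylbenzoyl}oxy)-6-methylbenzoate, via O-boryl didepside 6 (not isolated), via aryl boronate 7 (not isolated), via O-boryl tridepside 8 (not isolated)
Conditions: (i) HBpin (1.2 equiv), B2pin2 (1.0 equiv), [Ir(OMe)(cod)]2 (2 mol %), dtbpy (4 mol %), THF, 80 °C; evaporate volatiles; (ii) 5 (3 equiv), Cu(OTf)2 (2.2 equiv), pyridine (4 equiv), 4 Å MS, MeCN, 60 °C, Ar; aq. NH4Cl
Reagents that add atoms: pinacolborane, CC1(C)OBOC1(C)C, and bis(pinacolato)diboron, CC1(C)OB(OC1(C)C)B1OC(C)(C)C(C)(C)O1 (boryl groups in 6, 7 and 8 only; every heavy atom of 9 comes from 4 and 5)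
Why: Proposed new method: a formal C–H acyloxylation that makes the depside bond from the aryl side; the phenol of 4 is first capped as its O–Bpin ether (6), the iridium trisboryl catalyst then borylates the only C–H with no ortho substituent (C4 of the 2-methoxy-6-methylbenzoyl ring, giving 7), the aryl group is passed from boron to a copper(II) carboxylate of 5, a second Cu(II) oxidises this to aryl–Cu(III)–carboxylate, and C(aryl)–O reductive elimination gives the ester, so the crowded 2,6-disubstituted acyl carbon never has to be attacked by a weak phenol nucleophile; the hydrogen-bonded salicylate OH of 5 and the O–Bpin-masked OH of ring A should be poor O-arylation partners, and aqueous work-up cleaves the O–Bpin of 8; the closest known reactions are one-pot iridium C–H borylation / Chan–Lam etherification or amination of arenes and the copper(II) triflate-mediated coupling of arylboronic acids with carboxylic acids, which have not been combined or applied to free hydroxy-benzoic acids and depsides; no stereocentre is formed.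

Step 3
Reactants: 9 methyl 2-hydroxy-4-({4-[(2-hydroxy-6-methylbenzoyl)oxy]-2-methoxy-6-methylbenzoyl}oxy)-6-methylbenzoate
Product: 12 methyl 4-({4-[(2,4-dihydroxy-6-methylbenzoyl)oxy]-2-methoxy-6-methylbenzoyl}oxy)-2-hydroxy-6-methylbenzoate, via bis-O-boryl tridepside 10 (not isolated), via ring C boronate 11 (not isolated)
Conditions: (i) HBpin (2.4 equiv), B2pin2 (1.0 equiv), [Ir(OMe)(cod)]2 (2 mol %), dtbpy (4 mol %), THF, 80 °C; evaporate volatiles; (ii) Oxone, acetone–H2O, rt, 15 min
Reagents that add atoms: potassium peroxymonosulfate (Oxone), [K+].[O-]S(=O)(=O)OO (gives the new phenolic O of 12); pinacolborane, CC1(C)OBOC1(C)C, and bis(pinacolato)diboron, CC1(C)OB(OC1(C)C)B1OC(C)(C)C(C)(C)O1 (boryl groups in 10 and 11 only)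
Why: One-pot sterically controlled iridium-catalysed C–H borylation / oxidation: all four C–H bonds of rings A and B are flanked by two substituents, so only C4 of the terminal 2-hydroxy-6-methylbenzoyl ring is borylated, and Oxone converts C–B into C–OH by 1,2-aryl migration at near-neutral pH, where the two hindered depside esters survive; no stereocentre is formed.

**Compound list**
1 | methyl 2,4-dihydroxy-6-methylbenzoate (methyl orsellinate) | COC(=O)c1c(C)cc(O)cc1O | starting material
2 | 2-methoxy-6-methylbenzoic acid | COc1cccc(C)c1C(=O)O | starting material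
3 | 2-methoxy-6-methylbenzoic trifluoroacetic anhydride | COc1cccc(C)c1C(=O)OC(=O)C(F)(F)F | intermediate (not isolated)
4 | methyl 2-hydroxy-4-[(2-methoxy-6-methylbenzoyl)oxy]-6-methylbenzoate | COC(=O)c1c(C)cc(OC(=O)c2c(C)cccc2OC)cc1O | intermediate
5 | 2-hydroxy-6-methylbenzoic acid (6-methylsalicylic acid) | Cc1cccc(O)c1C(=O)O | starting material
6 | methyl 4-[(2-methoxy-6-methylbenzoyl)oxy]-6-methyl-2-[(4,4,5,5-tetramethyl-1,3,2-dioxaborolan-2-yl)oxy]benzoate | COC(=O)c1c(C)cc(OC(=O)c2c(C)cccc2OC)cc1OB3OC(C)(C)C(C)(C)O3 | intermediate (not isolated)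
7 | methyl 4-{[2-methoxy-6-methyl-4-(4,4,5,5-tetramethyl-1,3,2-dioxaborolan-2-yl)benzoyl]oxy}-6-methyl-2-[(4,4,5,5-tetramethyl-1,3,2-dioxaborolan-2-yl)oxy]benzoate | COC(=O)c1c(C)cc(OC(=O)c2c(C)cc(B3OC(C)(C)C(C)(C)O3)cc2OC)cc1OB4OC(C)(C)C(C)(C)O4 | intermediate (not isolated)
8 | O-pinacolboryl ether (at the ring A 2-OH) of 9 | COC(=O)c1c(C)cc(OC(=O)c2c(C)cc(OC(=O)c3c(C)cccc3O)cc2OC)cc1OB4OC(C)(C)C(C)(C)O4 | intermediate (not isolated)
9 | methyl 2-hydroxy-4-({4-[(2-hydroxy-6-methylbenzoyl)oxy]-2-methoxy-6-methylbenzoyl}oxy)-6-methylbenzoate | COC(=O)c1c(C)cc(OC(=O)c2c(C)cc(OC(=O)c3c(C)cccc3O)cc2OC)cc1O | intermediate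
10 | bis(O-pinacolboryl) ether of 9 (both phenolic OH as O–Bpin) | COC(=O)c1c(C)cc(OC(=O)c2c(C)cc(OC(=O)c3c(C)cccc3OB5OC(C)(C)C(C)(C)O5)cc2OC)cc1OB4OC(C)(C)C(C)(C)O4 | intermediate (not isolated)
11 | 10 carrying a further Bpin group on C4 of ring C | COC(=O)c1c(C)cc(OC(=O)c2c(C)cc(OC(=O)c3c(C)cc(B6OC(C)(C)C(C)(C)O6)cc3OB5OC(C)(C)C(C)(C)O5)cc2OC)cc1OB4OC(C)(C)C(C)(C)O4 | intermediate (not isolated)
12 | methyl 4-({4-[(2,4-dihydroxy-6-methylbenzoyl)oxy]-2-methoxy-6-methylbenzoyl}oxy)-2-hydroxy-6-methylbenzoate | COC(=O)c1c(C)cc(OC(=O)c2c(C)cc(OC(=O)c3c(C)cc(O)cc3O)cc2OC)cc1O | target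

**Step count:** 3 steps in total; longest linear sequence 3 steps (1 + 2 → 4 → 9 → 12).

**Steps most likely to fail, with fallbacks**

Step 2 (the proposed new step). The risks are slow boron-to-copper transfer from the pinacol boronate, protodeboronation or hydroxylation of 7, and O-arylation of a phenol instead of the carboxylate. The fallback uses only known chemistry, sets out from 4 and comes back at 9. Compound 4 is taken through the standard one-pot borylation (through 6 and 7) and Oxone oxidation to the phenol methyl 2-hydroxy-4-[(4-hydroxy-2-methoxy-6-methylbenzoyl)oxy]-6-methylbenzoate F1. The depside bond is then made from the acyl side: F1 and 5 are condensed with TFAA in toluene at room temperature, through 2-hydroxy-6-methylbenzoic trifluoroacetic anhydride F2. Only the free 4-OH of ring B is acylated, because both other hydroxyls are chelated, and this gives 9.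

Step 3. The risks are incomplete borylation of a poorly soluble tridepside carrying two boryl ethers, and over-oxidation of the resorcinol-type product by Oxone. The fallback sets out from 4, with 1 as the source of ring C, and comes back at 12. The ring C oxygen is brought in as a benzyl ether instead of being made by C–H oxidation. Compound 1 is benzylated at the free 4-OH (BnBr, K2CO3, acetone, reflux) to methyl 4-(benzyloxy)-2-hydroxy-6-methylbenzoate F3. Saponification (KOH, aq. DMSO, 80 °C) gives 4-(benzyloxy)-2-hydroxy-6-methylbenzoic acid F4. Compound 4 is run through the step 2 protocol with F4 in place of 5 (through 6, 7 and the O-pinacolboryl ether F5 of the benzyl-protected tridepside) to give methyl 4-[(4-{[4-(benzyloxy)-2-hydroxy-6-methylbenzoyl]oxy}-2-methoxy-6-methylbenzoyl)oxy]-2-hydroxy-6-methylbenzoate F6. Hydrogenolysis (H2, Pd/C, EtOAc, rt) removes the benzyl group and gives 12.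

Step 1. The risks are C-acylation of the electron-rich ring of 1 by the aroyl cation and incomplete activation of 2. The fallback sets out from 2 and comes back at 4. It replaces the acid-mediated mixed-anhydride coupling by a base-mediated acid chloride / phenoxide acylation. Acid 2 with (COCl)2 and catalytic DMF in CH2Cl2 gives 2-methoxy-6-methylbenzoyl chloride F7. F7 reacts with the more acidic, non-chelated 4-phenoxide of 1 (K2CO3, acetone, rt) to give 4.

**Further compounds**
F1 | step 2 | methyl 2-hydroxy-4-[(4-hydroxy-2-methoxy-6-methylbenzoyl)oxy]-6-methylbenzoate | COC(=O)c1c(C)cc(OC(=O)c2c(C)cc(O)cc2OC)cc1O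
F2 | step 2 | 2-hydroxy-6-methylbenzoic trifluoroacetic anhydride | Cc1cccc(O)c1C(=O)OC(=O)C(F)(F)F
F3 | step 3 | methyl 4-(benzyloxy)-2-hydroxy-6-methylbenzoate | COC(=O)c1c(C)cc(OCc2ccccc2)cc1O
F4 | step 3 | 4-(benzyloxy)-2-hydroxy-6-methylbenzoic acid | Cc1cc(OCc2ccccc2)cc(O)c1C(=O)O
F5 | step 3 | O-pinacolboryl ether (at the ring A 2-OH) of F6 | COC(=O)c1c(C)cc(OC(=O)c2c(C)cc(OC(=O)c3c(C)cc(OCc5ccccc5)cc3O)cc2OC)cc1OB4OC(C)(C)C(C)(C)O4
F6 | step 3 | methyl 4-[(4-{[4-(benzyloxy)-2-hydroxy-6-methylbenzoyl]oxy}-2-methoxy-6-methylbenzoyl)oxy]-2-hydroxy-6-methylbenzoate | COC(=O)c1c(C)cc(OC(=O)c2c(C)cc(OC(=O)c3c(C)cc(OCc4ccccc4)cc3O)cc2OC)cc1O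
F7 | step 1 | 2-methoxy-6-methylbenzoyl chloride | COc1cccc(C)c1C(=O)Cl
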